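**Retrosynthetic overview**
- Ester C–O bond: the target is cut into linoleic acid and the C20 allylic alcohol; acylation is the last step.
- Feature used: ring carbon C1′ is the only stereocentre. It carries H and the C9 chain, lies between quaternary C6′ and C2′, and is allylic to the ring alkene C2′=C3′. The C1′–H bond is therefore traced back, with a 1,3-shift of the alkene, to an (R)-hydroxyl on C3′ of a C1′=C2′ cyclohexenol that already carries the whole chain (Mitsunobu sulfonylhydrazide displacement, then allylic diazene retro-ene).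
- The (R)-carbinol comes from the enone by Corey–Bakshi–Shibata reduction. The C1′–C9 bond of the enone comes from Stork–Danheiser addition of a C11 homoallylic lithium reagent to the isobutyl vinylogous ester of 2,4,4-trimethylcyclohexane-1,3-dione.
- The C11 iodide comes from geraniol: silylation, oxidation of the (E)-terminal methyl group, methylenation, hydroboration, iodination.
- Ring order: the single cyclohexene ring is carried in from 4,4-dimethylcyclohexane-1,3-dione; no ring is closed in the route.

Key step: step 11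

Remark on the chemistry: the primary allylic oxygen is carried as its tert-butyldiphenylsilyl ether, because this group must outlast the aqueous acid of step 9. Primed locants refer to the ring of the target (C1′ bears the chain, C2′ the methyl group, C6′ the gem-dimethyl group).

**Step 1**
Reactants: 1 geraniol
Product: 2 tert-butyl{[(2E)-3,7-dimethylocta-2,6-dien-1-yl]oxy}diphenylsilane
Conditions: TBDPSCl, imidazole, DMF, 0 °C to rt
Reagents that add atoms: tert-butyl(chloro)diphenylsilane, CC(C)(C)[Si](Cl)(c1ccccc1)c1ccccc1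
Why: Imidazole-promoted O-silylation of a primary allylic alcohol is reliable, and the resulting silyl ether should tolerate the oxidants, the organolithium and the dilute acid used later.

**Step 2**
Reactants: 2 tert-butyl{[(2E)-3,7-dimethylocta-2,6-dien-1-yl]oxy}diphenylsilane
Product: 3 (2E,6E)-8-(tert-butyldiphenylsilyloxy)-2,6-dimethylocta-2,6-dien-1-ol
Conditions: SeO2 (cat.), t-BuOOH, salicylic acid (cat.), CH2Cl2, rt
Reagents that add atoms: selenium dioxide, O=[Se]=O (catalytic oxygen carrier); tert-butyl hydroperoxide, CC(C)(C)OO (terminal oxygen source)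
Why: Riley allylic oxidation (ene reaction, then [2,3]-sigmatropic shift) attacks the electron-rich terminal trisubstituted alkene at its (E)-methyl group, so the (6E)-allylic alcohol should form while the alkene next to the silyloxy group is left alone; any enal from over-oxidation is the product of step 3 and is carried along.

**Step 3**
Reactants: 3 (2E,6E)-8-(tert-butyldiphenylsilyloxy)-2,6-dimethylocta-2,6-dien-1-ol
Product: 4 (2E,6E)-8-(tert-butyldiphenylsilyloxy)-2,6-dimethylocta-2,6-dienal
Conditions: MnO2, CH2Cl2, rt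
Reagents that add atoms: none
Why: MnO2 oxidises allylic alcohols selectively to the conjugated enal without touching the silyl ether or isomerising the (E)-alkene.

**Step 4**
Reactants: 4 (2E,6E)-8-(tert-butyldiphenylsilyloxy)-2,6-dimethylocta-2,6-dienal
Product: 5 tert-butyl{[(2E,6E)-3,7-dimethylnona-2,6,8-trien-1-yl]oxy}diphenylsilane
Conditions: Ph3PCH3Br, KOt-Bu, THF, 0 °C to rt
Reagents that add atoms: methyltriphenylphosphonium bromide, C[P+](c1ccccc1)(c1ccccc1)c1ccccc1.[Br-]
Why: Wittig methylenation of an α-methyl enal with the unstabilised ylide is fast and does not affect the existing (E)-trisubstituted alkenes.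

**Step 5**
Reactants: 5 tert-butyl{[(2E,6E)-3,7-dimethylnona-2,6,8-trien-1-yl]oxy}diphenylsilane
Product: 6 (3E,7E)-9-(tert-butyldiphenylsilyloxy)-3,7-dimethylnona-3,7-dien-1-ol
Conditions: 9-BBN, THF, 0 °C to rt; then aq. NaOH, H2O2, 0 °C
Reagents that add atoms: hydrogen peroxide, OO
Why: Hydroboration–oxidation with the bulky dialkylborane should occur only at the monosubstituted terminal alkene of the diene, with boron on the terminal carbon, giving the anti-Markovnikov homoallylic alcohol and leaving both trisubstituted alkenes intact.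

**Step 6**
Reactants: 6 (3E,7E)-9-(tert-butyldiphenylsilyloxy)-3,7-dimethylnona-3,7-dien-1-ol
Product: 7 tert-butyl{[(2E,6E)-9-iodo-3,7-dimethylnona-2,6-dien-1-yl]oxy}diphenylsilane
Conditions: I2, PPh3, imidazole, CH2Cl2, 0 °C to rt
Reagents that add atoms: iodine, II
Why: Appel-type iodination converts the primary alcohol into the iodide by SN2 displacement of the oxyphosphonium group under near-neutral conditions that the silyl ether tolerates.

**Step 7**
Reactants: 8 4,4-dimethylcyclohexane-1,3-dione
Product: 9 2,4,4-trimethylcyclohexane-1,3-dione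
Conditions: MeI, aq. NaOH, dioxane, 60 °C
Reagents that add atoms: iodomethane, CI
Why: Alkylation of the stabilised 1,3-dione enolate in a protic medium favours C-methylation at C2 over O-methylation, as in the standard preparation of 2-methylcyclohexane-1,3-diones.

**Step 8**
Reactants: 9 2,4,4-trimethylcyclohexane-1,3-dione
Product: 10 3-(2-methylpropoxy)-2,6,6-trimethylcyclohex-2-en-1-one
Conditions: i-BuOH, TsOH·H2O (cat.), toluene, reflux, Dean–Stark
Reagents that add atoms: 2-methylpropan-1-ol, CC(C)CO
Why: Acid-catalysed vinylogous ester formation under equilibrating conditions should place the alkoxy group on the carbonyl carbon remote from the gem-dimethyl group, leaving the C=O next to CMe2 for the next step.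

**Step 9**
Reactants: 7 tert-butyl{[(2E,6E)-9-iodo-3,7-dimethylnona-2,6-dien-1-yl]oxy}diphenylsilane; 10 3-(2-methylpropoxy)-2,6,6-trimethylcyclohex-2-en-1-one
Product: 13 3-[(3E,7E)-9-(tert-butyldiphenylsilyloxy)-3,7-dimethylnona-3,7-dien-1-yl]-2,4,4-trimethylcyclohex-2-en-1-one, via homoallylic organolithium 11 (not isolated), via lithium alkoxide adduct 12 (not isolated)
Conditions: 7, t-BuLi (2.0 equiv), Et2O/pentane, −78 °C; then 10, −78 to 0 °C; then 1 M aq. HCl, THF, 0 °C to rt
Reagents that add atoms: water, O
Why: Stork–Danheiser alkylative carbonyl transposition: iodine–lithium exchange gives the primary alkyllithium, which adds 1,2 to the vinylogous ester carbonyl (no α-hydrogen on the gem-dimethyl side), and dilute acid then ionises the tertiary allylic carbinol and hydrolyses the enol ether to the transposed enone with the chain on the carbon next to CMe2.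

**Step 10**
Reactants: 13 3-[(3E,7E)-9-(tert-butyldiphenylsilyloxy)-3,7-dimethylnona-3,7-dien-1-yl]-2,4,4-trimethylcyclohex-2-en-1-one
Product: 14 (1R)-3-[(3E,7E)-9-(tert-butyldiphenylsilyloxy)-3,7-dimethylnona-3,7-dien-1-yl]-2,4,4-trimethylcyclohex-2-en-1-ol
Conditions: (S)-2-methyl-CBS-oxazaborolidine [(3aS)-1-methyl-3,3-diphenyltetrahydro-1H,3H-pyrrolo[1,2-c][1,3,2]oxazaborole] (0.3 equiv), catecholborane, toluene, −78 °C
Reagents that add atoms: none
Why: Corey–Bakshi–Shibata reduction: the ketone should bind the oxazaborolidine boron anti to its larger, α-methylated alkenyl flank, so hydride from the coordinated borane reaches the face that gives the (R)-carbinol with the (S)-catalyst, and catecholborane leaves the chain alkenes alone.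

**Step 11**
Reactants: 14 (1R)-3-[(3E,7E)-9-(tert-butyldiphenylsilyloxy)-3,7-dimethylnona-3,7-dien-1-yl]-2,4,4-trimethylcyclohex-2-en-1-ol
Product: 17 tert-butyl{[(2E,6E)-3,7-dimethyl-9-[(1S)-2,6,6-trimethylcyclohex-2-en-1-yl]nona-2,6-dien-1-yl]oxy}diphenylsilane, via allylic sulfonylhydrazine 15 (not isolated), via allylic diazene 16 (not isolated)
Conditions: 2-nitrobenzenesulfonylhydrazide, PPh3, DEAD, N-methylmorpholine, −30 °C; then 23 °C
Reagents that add atoms: none
Why: PPh3/DEAD convert the C3′ hydroxyl into an oxyphosphonium leaving group that the acidic sulfonamide N–H of 2-nitrobenzenesulfonylhydrazide displaces by SN2 with inversion to give 15; on warming, 15 loses 2-nitrobenzenesulfinic acid to the monoalkyl diazene 16, which passes its N–H hydrogen to C1′ through a six-membered retro-ene transition state while N2 leaves and the alkene moves to C2′=C3′. The closest known reaction type is this same Mitsunobu sulfonylhydrazide displacement and allylic diazene rearrangement (reductive 1,3-transposition) of secondary cyclohex-2-enols. No ring is closed and no skeletal bond is formed; only the C1′–H bond is made. The new C1′ stereocentre is controlled by the C3′ carbinol set in step 10: inversion places nitrogen on the ring face opposite the former oxygen, and the concerted suprafacial shift delivers hydrogen to C1′ on that nitrogen-bearing face, which turns (R)-C3′–O into (S)-C1′–H. The step needs direct (SN2) rather than allylically shifted or ionising substitution, and no elimination to a ring diene; the distal terminus C1′ is fully substituted and sits next to quaternary C6′, the carbinol has a CH2 neighbour, and the low temperature should keep the oxyphosphonium from ionising. The chain alkenes are trisubstituted and so inert to any diimide from reagent decomposition, and the silyl ether is untouched.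

**Step 12**
Reactants: 17 tert-butyl{[(2E,6E)-3,7-dimethyl-9-[(1S)-2,6,6-trimethylcyclohex-2-en-1-yl]nona-2,6-dien-1-yl]oxy}diphenylsilane
Product: 18 (2E,6E)-3,7-dimethyl-9-[(1S)-2,6,6-trimethylcyclohex-2-en-1-yl]nona-2,6-dien-1-ol
Conditions: Bu4NF, THF, 0 °C to rt
Reagents that add atoms: none
Why: Fluoride-driven Si–O cleavage should free the primary allylic alcohol without touching the three alkenes or the C1′ stereocentre.

**Step 13**
Reactants: 18 (2E,6E)-3,7-dimethyl-9-[(1S)-2,6,6-trimethylcyclohex-2-en-1-yl]nona-2,6-dien-1-ol; 19 linoleic acid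
Product: 21 (2E,6E)-3,7-dimethyl-9-[(1S)-2,6,6-trimethylcyclohex-2-en-1-yl]nona-2,6-dien-1-yl (9Z,12Z)-octadeca-9,12-dienoate, via Yamaguchi mixed anhydride 20 (not isolated)
Conditions: 19, 2,4,6-trichlorobenzoyl chloride, Et3N, toluene, rt; then 18, DMAP, rt, argon
Reagents that add atoms: none
Why: Yamaguchi esterification: DMAP should transfer the unhindered aliphatic acyl group of the mixed anhydride to the primary alcohol under mild, non-isomerising conditions that preserve the skipped (Z,Z)-diene and the allylic ester.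

**Compound list**
1 | geraniol, (2E)-3,7-dimethylocta-2,6-dien-1-ol | CC(C)=CCC/C(C)=C/CO | starting material
2 | tert-butyl{[(2E)-3,7-dimethylocta-2,6-dien-1-yl]oxy}diphenylsilane | CC(C)=CCC/C(C)=C/CO[Si](c1ccccc1)(c1ccccc1)C(C)(C)C | intermediate
3 | (2E,6E)-8-(tert-butyldiphenylsilyloxy)-2,6-dimethylocta-2,6-dien-1-ol | OC/C(C)=C/CC/C(C)=C/CO[Si](c1ccccc1)(c1ccccc1)C(C)(C)C | intermediate
4 | (2E,6E)-8-(tert-butyldiphenylsilyloxy)-2,6-dimethylocta-2,6-dienal | O=C/C(C)=C/CC/C(C)=C/CO[Si](c1ccccc1)(c1ccccc1)C(C)(C)C | intermediate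
5 | tert-butyl{[(2E,6E)-3,7-dimethylnona-2,6,8-trien-1-yl]oxy}diphenylsilane | C=C/C(C)=C/CC/C(C)=C/CO[Si](c1ccccc1)(c1ccccc1)C(C)(C)C | intermediate
6 | (3E,7E)-9-(tert-butyldiphenylsilyloxy)-3,7-dimethylnona-3,7-dien-1-ol | OCC/C(C)=C/CC/C(C)=C/CO[Si](c1ccccc1)(c1ccccc1)C(C)(C)C | intermediate
7 | tert-butyl{[(2E,6E)-9-iodo-3,7-dimethylnona-2,6-dien-1-yl]oxy}diphenylsilane | ICC/C(C)=C/CC/C(C)=C/CO[Si](c1ccccc1)(c1ccccc1)C(C)(C)C | intermediate
8 | 4,4-dimethylcyclohexane-1,3-dione | CC1(C)CCC(=O)CC1=O | starting material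
9 | 2,4,4-trimethylcyclohexane-1,3-dione | CC1C(=O)CCC(C)(C)C1=O | intermediate
10 | 3-(2-methylpropoxy)-2,6,6-trimethylcyclohex-2-en-1-one | CC(C)COC1=C(C)C(=O)C(C)(C)CC1 | intermediate
11 | [(3E,7E)-9-(tert-butyldiphenylsilyloxy)-3,7-dimethylnona-3,7-dien-1-yl]lithium | [Li]CC/C(C)=C/CC/C(C)=C/CO[Si](c1ccccc1)(c1ccccc1)C(C)(C)C | intermediate (not isolated)
12 | lithium 1-[(3E,7E)-9-(tert-butyldiphenylsilyloxy)-3,7-dimethylnona-3,7-dien-1-yl]-3-(2-methylpropoxy)-2,6,6-trimethylcyclohex-2-en-1-olate (racemic) | [Li]OC1(CC/C(C)=C/CC/C(C)=C/CO[Si](c2ccccc2)(c2ccccc2)C(C)(C)C)C(C)=C(OCC(C)C)CCC1(C)C | intermediate (not isolated)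
13 | 3-[(3E,7E)-9-(tert-butyldiphenylsilyloxy)-3,7-dimethylnona-3,7-dien-1-yl]-2,4,4-trimethylcyclohex-2-en-1-one | O=C1CCC(C)(C)C(CC/C(C)=C/CC/C(C)=C/CO[Si](c2ccccc2)(c2ccccc2)C(C)(C)C)=C1C | intermediate
14 | (1R)-3-[(3E,7E)-9-(tert-butyldiphenylsilyloxy)-3,7-dimethylnona-3,7-dien-1-yl]-2,4,4-trimethylcyclohex-2-en-1-ol | O[C@@H]1CCC(C)(C)C(CC/C(C)=C/CC/C(C)=C/CO[Si](c2ccccc2)(c2ccccc2)C(C)(C)C)=C1C | intermediate
15 | N-{(1S)-3-[(3E,7E)-9-(tert-butyldiphenylsilyloxy)-3,7-dimethylnona-3,7-dien-1-yl]-2,4,4-trimethylcyclohex-2-en-1-yl}-2-nitrobenzenesulfonohydrazide | NN([C@H]1CCC(C)(C)C(CC/C(C)=C/CC/C(C)=C/CO[Si](c2ccccc2)(c2ccccc2)C(C)(C)C)=C1C)S(=O)(=O)c1ccccc1[N+](=O)[O-] | intermediate (not isolated)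
16 | {(1S)-3-[(3E,7E)-9-(tert-butyldiphenylsilyloxy)-3,7-dimethylnona-3,7-dien-1-yl]-2,4,4-trimethylcyclohex-2-en-1-yl}diazene | N=N[C@H]1CCC(C)(C)C(CC/C(C)=C/CC/C(C)=C/CO[Si](c2ccccc2)(c2ccccc2)C(C)(C)C)=C1C | intermediate (not isolated)
17 | tert-butyl{[(2E,6E)-3,7-dimethyl-9-[(1S)-2,6,6-trimethylcyclohex-2-en-1-yl]nona-2,6-dien-1-yl]oxy}diphenylsilane | CC(C)(C)[Si](c1ccccc1)(c1ccccc1)OC/C=C(\C)CC/C=C(\C)CC[C@@H]1C(C)=CCCC1(C)C | intermediate
18 | (2E,6E)-3,7-dimethyl-9-[(1S)-2,6,6-trimethylcyclohex-2-en-1-yl]nona-2,6-dien-1-ol | OC/C=C(\C)CC/C=C(\C)CC[C@@H]1C(C)=CCCC1(C)C | intermediate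
19 | linoleic acid, (9Z,12Z)-octadeca-9,12-dienoic acid | CCCCC/C=C\C/C=C\CCCCCCCC(=O)O | starting material
20 | (9Z,12Z)-octadeca-9,12-dienoic 2,4,6-trichlorobenzoic anhydride | CCCCC/C=C\C/C=C\CCCCCCCC(=O)OC(=O)c1c(Cl)cc(Cl)cc1Cl | intermediate (not isolated)
21 | (2E,6E)-3,7-dimethyl-9-[(1S)-2,6,6-trimethylcyclohex-2-en-1-yl]nona-2,6-dien-1-yl (9Z,12Z)-octadeca-9,12-dienoate | CCCCC/C=C\C/C=C\CCCCCCCC(=O)OC/C=C(\C)CC/C=C(\C)CC[C@@H]1C(C)=CCCC1(C)C | target

**Step count**
Total: 13 steps. Longest linear sequence: 11 steps (geraniol 1 to 21 through steps 1–6 and 9–13); the dione branch (steps 7 and 8) joins at step 9.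

**Steps most likely to fail**

Step 11 (key step). Displacement at the ring carbinol may be slower than thermal decomposition of the sulfonylhydrazide. Ionisation of the activated alcohol, attack with allylic shift, or elimination to a ring diene would erode the transfer of configuration from C3′ to C1′. The fallback delivers the hydride from palladium instead of from a diazene. It sets out from 14, which is formylated (formic acid, DCC, DMAP, CH2Cl2, 0 °C) to the (1R)-allylic formate F1. Treatment with Pd(OAc)2 (cat.) and n-Bu3P in THF at reflux should give zerovalent palladium in situ, which ionises the formate anti to the leaving group. The π-allylpalladium formate loses CO2, and the resulting palladium hydride is passed from the metal face to the more substituted allyl terminus C1′ (Tsuji formate hydrogenolysis). Hydrogen again arrives anti to the former oxygen, and the route is rejoined at 17.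

Step 9. The 1,2-addition may be slow at a carbonyl that is flanked by CMe2 and deactivated as a vinylogous ester, so γ-deprotonation of 10 by the basic organolithium or Wurtz-type coupling during the exchange may compete. The fallback changes the electrophile and the way the carbonyl is transposed. It sets out from 7, which is converted into 11 as before and added at −78 °C to purchasable 2,6,6-trimethylcyclohex-2-en-1-one (CC1=CCCC(C)(C)C1=O), a more electrophilic simple enone, to give the tertiary allylic alcohol 1-[(3E,7E)-9-(tert-butyldiphenylsilyloxy)-3,7-dimethylnona-3,7-dien-1-yl]-2,6,6-trimethylcyclohex-2-en-1-ol F2. Babler–Dauben oxidative 1,3-transposition with pyridinium chlorochromate C5H5NH[CrO3Cl] in CH2Cl2 should then move the oxygen to the far alkene carbon and oxidise it, and the route is rejoined at 13.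

Step 10. Facial selectivity may be poor if the catalyst does not distinguish the CH2 flank from the fully substituted alkenyl flank well enough, and any shortfall in enantiomeric purity passes directly to C1′ of the target. The fallback replaces asymmetric reduction by resolution. It sets out from 13, which is reduced under Luche conditions (NaBH4, CeCl3·7H2O, MeOH, 0 °C) to the racemic allylic alcohol F3. Lipase-catalysed acylation (Burkholderia cepacia lipase, vinyl acetate, hexane, rt) should acylate the (R)-enantiomer faster, as expected from the empirical rule for secondary alcohols with the substituted alkenyl flank as the large group. This gives the (1R)-acetate F4 beside the unreacted (1S)-alcohol F5, which are separated by chromatography. Methanolysis of F4 (K2CO3, MeOH, rt) rejoins the route at 14; F5 can be re-oxidised with MnO2 to 13 and recycled.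

**Further compounds**
F1 | step 11 | (1R)-3-[(3E,7E)-9-(tert-butyldiphenylsilyloxy)-3,7-dimethylnona-3,7-dien-1-yl]-2,4,4-trimethylcyclohex-2-en-1-yl formate | O=CO[C@@H]1CCC(C)(C)C(CC/C(C)=C/CC/C(C)=C/CO[Si](c2ccccc2)(c2ccccc2)C(C)(C)C)=C1C
F2 | step 9 | 1-[(3E,7E)-9-(tert-butyldiphenylsilyloxy)-3,7-dimethylnona-3,7-dien-1-yl]-2,6,6-trimethylcyclohex-2-en-1-ol (racemic) | CC1=CCCC(C)(C)C1(O)CC/C(C)=C/CC/C(C)=C/CO[Si](c1ccccc1)(c1ccccc1)C(C)(C)C
F3 | step 10 | rac-3-[(3E,7E)-9-(tert-butyldiphenylsilyloxy)-3,7-dimethylnona-3,7-dien-1-yl]-2,4,4-trimethylcyclohex-2-en-1-ol | OC1CCC(C)(C)C(CC/C(C)=C/CC/C(C)=C/CO[Si](c2ccccc2)(c2ccccc2)C(C)(C)C)=C1C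
F4 | step 10 | (1R)-3-[(3E,7E)-9-(tert-butyldiphenylsilyloxy)-3,7-dimethylnona-3,7-dien-1-yl]-2,4,4-trimethylcyclohex-2-en-1-yl acetate | CC(=O)O[C@@H]1CCC(C)(C)C(CC/C(C)=C/CC/C(C)=C/CO[Si](c2ccccc2)(c2ccccc2)C(C)(C)C)=C1C
F5 | step 10 | (1S)-3-[(3E,7E)-9-(tert-butyldiphenylsilyloxy)-3,7-dimethylnona-3,7-dien-1-yl]-2,4,4-trimethylcyclohex-2-en-1-ol | O[C@H]1CCC(C)(C)C(CC/C(C)=C/CC/C(C)=C/CO[Si](c2ccccc2)(c2ccccc2)C(C)(C)C)=C1C
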